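## Retrosynthetic overview

1. Germacrane numbering is used for atom labels: C6 is the lactone CH–O, C7 the ring-fusion CH, C8 the ester CH, C10 carries C14H2OAc, C4 carries C15H3. The last ring bond made is C2=C3 (Z), by ring-closing metathesis of an acyclic ene–diene, followed by desilylation.
2. The C8 ester comes from Yamaguchi acylation with bis-silylated (S)-2-methylglyceric acid, made from (R)-3-bromo-2-hydroxy-2-methylpropanoic acid.
3. The C7–C8 bond, which sets C7 and C8 from C6, comes from a zinc Barbier allylation of (3E)-3-(acetoxymethyl)hexa-3,5-dienal with a 3-(bromomethyl)butenolide.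
4. The butenolide comes from (S)-β-citronellene (C4) by ozonolysis, organocatalytic α-oxyamination (C6), Morita–Baylis–Hillman reaction, lactonisation and SN2' bromination. The dienal comes from an alkylated phosphonoacetate and acrolein (Horner–Wadsworth–Emmons).
5. Ring order: γ-lactone first (step 4), ten-membered carbocycle last (step 16).

Assumption: (S)-β-citronellene and (R)-3-bromo-2-hydroxy-2-methylpropanoic acid are bought in high enantiomeric purity; the route is a literature-informed proposal, not an executed synthesis.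

## Route

**Step 1**
Reactants: 1 (3S)-3,7-dimethylocta-1,6-diene
Product: 3 (4S)-4-methylhex-5-enal, via secondary ozonide 2 (not isolated)
Conditions: O3 (1 equiv), CH2Cl2, −78 °C; then PPh3, −78 °C to rt
Reagents that add atoms: ozone, [O-][O+]=O
Why: Ozonolysis (Criegee mechanism) is much faster at the electron-rich trisubstituted alkene than at the vinyl group, so only the isopropylidene end is cleaved and the C4 stereocentre is untouched.

**Step 2**
Reactants: 3 (4S)-4-methylhex-5-enal
Product: 4 (2S,4S)-4-methyl-2-[(2,2,6,6-tetramethylpiperidin-1-yl)oxy]hex-5-enal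
Conditions: TEMPO (1.5 equiv), CuCl2 (10 mol %), (5S)-5-benzyl-2,2,3-trimethylimidazolidin-4-one·CF3CO2H (20 mol %), air, acetone, −10 °C
Reagents that add atoms: TEMPO, CC1(C)CCCC(C)(C)N1[O]
Why: Organocatalytic enamine α-oxyamination: the benzyl group of the (5S) catalyst shields one face of the E-enamine, so the C–O bond forms on the open face and sets C6 as S under catalyst control.

**Step 3**
Reactants: 4 (2S,4S)-4-methyl-2-[(2,2,6,6-tetramethylpiperidin-1-yl)oxy]hex-5-enal; 5 methyl acrylate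
Product: 6 methyl (4S,6S)-3-hydroxy-6-methyl-2-methylidene-4-[(2,2,6,6-tetramethylpiperidin-1-yl)oxy]oct-7-enoate (C3 epimers)
Conditions: 5 (5 equiv), quinuclidine (0.5 equiv), MeOH (1 equiv), neat, rt, 2–4 d
Reagents that add atoms: none
Why: Morita–Baylis–Hillman reaction of the activated α-alkoxy aldehyde; the new carbinol centre forms as a mixture, which does not matter because it becomes sp2 in step 5.

**Step 4**
Reactants: 6 methyl (4S,6S)-3-hydroxy-6-methyl-2-methylidene-4-[(2,2,6,6-tetramethylpiperidin-1-yl)oxy]oct-7-enoate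
Product: 8 (5S)-4-hydroxy-3-methylidene-5-[(2S)-2-methylbut-3-en-1-yl]oxolan-2-one (C4 epimers), via diol ester 7 (not isolated)
Conditions: Zn dust, AcOH/THF/H2O (3:1:1), 60 °C; then TsOH·H2O (cat.), CH2Cl2, rt
Reagents that add atoms: none
Why: Zinc in acetic acid cleaves the N–O bond reductively and the freed C6 hydroxyl lactonises onto the methyl ester, forming the γ-lactone with C6 unchanged.

**Step 5**
Reactants: 8 (5S)-4-hydroxy-3-methylidene-5-[(2S)-2-methylbut-3-en-1-yl]oxolan-2-one
Product: 10 (5S)-3-(bromomethyl)-5-[(2S)-2-methylbut-3-en-1-yl]furan-2(5H)-one, via allylic mesylate 9 (not isolated)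
Conditions: Ms2O, Et3N, CH2Cl2, −20 °C; then LiBr, THF, 0 °C to rt
Reagents that add atoms: lithium bromide, [Li+].[Br-]
Why: Mesylation then SN2' displacement by bromide moves the double bond into the ring and gives the conjugated primary allylic bromide as the thermodynamic product; C6 is not involved.

**Step 6**
Reactants: 11 triethyl phosphonoacetate; 12 (2-bromoethoxy)(tert-butyl)dimethylsilane
Product: 14 ethyl 4-[(tert-butyldimethylsilyl)oxy]-2-(diethoxyphosphoryl)butanoate (racemic), via sodium phosphonate anion 13 (not isolated)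
Conditions: NaH, DMF, 0 °C; then 12, NaI (cat.), 60 °C
Reagents that add atoms: none
Why: SN2 alkylation of the stabilised phosphonate carbanion with a primary bromide.

**Step 7**
Reactants: 14 ethyl 4-[(tert-butyldimethylsilyl)oxy]-2-(diethoxyphosphoryl)butanoate; 15 acrolein
Product: 17 ethyl (2E)-2-{2-[(tert-butyldimethylsilyl)oxy]ethyl}penta-2,4-dienoate, via sodium phosphonate anion 16 (not isolated)
Conditions: NaH, THF, 0 °C; then 15, −78 to 0 °C
Reagents that add atoms: none
Why: Horner–Wadsworth–Emmons olefination; reversible addition favours the E ester with the vinyl group trans to the ester, which is the geometry needed for C1=C10 (minor Z isomer removed by chromatography).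

**Step 8**
Reactants: 17 ethyl (2E)-2-{2-[(tert-butyldimethylsilyl)oxy]ethyl}penta-2,4-dienoate
Product: 19 (2E)-2-{2-[(tert-butyldimethylsilyl)oxy]ethyl}penta-2,4-dien-1-ol, via dienal 18 (not isolated)
Conditions: i-Bu2AlH (2.5 equiv), CH2Cl2, −78 °C; aq. potassium sodium tartrate (KNaC4H4O6)
Reagents that add atoms: none
Why: 1,2-Reduction of the conjugated ester by the aluminium hydride gives the allylic alcohol without touching the diene or the silyl ether.

**Step 9**
Reactants: 19 (2E)-2-{2-[(tert-butyldimethylsilyl)oxy]ethyl}penta-2,4-dien-1-ol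
Product: 20 (2E)-2-{2-[(tert-butyldimethylsilyl)oxy]ethyl}penta-2,4-dien-1-yl acetate
Conditions: Ac2O, pyridine, DMAP (cat.), CH2Cl2, 0 °C to rt
Reagents that add atoms: acetic anhydride, CC(=O)OC(C)=O
Why: Nucleophile-catalysed acylation of the primary allylic alcohol installs the C14 acetate.

**Step 10**
Reactants: 20 (2E)-2-{2-[(tert-butyldimethylsilyl)oxy]ethyl}penta-2,4-dien-1-yl acetate
Product: 21 (2E)-2-(2-hydroxyethyl)penta-2,4-dien-1-yl acetate
Conditions: HF·pyridine, pyridine, THF, 0 °C to rt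
Reagents that add atoms: none
Why: Fluoride-driven Si–O cleavage of the primary silyl ether under buffered conditions leaves the allylic acetate intact.

**Step 11**
Reactants: 21 (2E)-2-(2-hydroxyethyl)penta-2,4-dien-1-yl acetate
Product: 22 (2E)-2-(2-oxoethyl)penta-2,4-dien-1-yl acetate
Conditions: Dess–Martin periodinane, pyridine, CH2Cl2, 0 °C, 30 min; used crude at once in step 14
Reagents that add atoms: none
Why: Dess–Martin oxidation is mild and non-enolising, so the β,γ-unsaturated aldehyde is obtained without migration of the double bond into conjugation.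

**Step 12**
Reactants: 23 (2R)-3-bromo-2-hydroxy-2-methylpropanoic acid
Product: 25 (2S)-2,3-dihydroxy-2-methylpropanoic acid, via sodium epoxy carboxylate 24 (not isolated)
Conditions: NaOH (3 equiv), H2O, 90 °C; then aq. HCl to pH 2, evaporate, extract with acetone
Reagents that add atoms: water, O
Why: Intramolecular Williamson closure to the epoxide and hydroxide opening at the CH2 terminus (SN2) never break a bond at the quaternary carbon, so its configuration is retained (the descriptor changes from R to S only through CIP priority).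

**Step 13**
Reactants: 25 (2S)-2,3-dihydroxy-2-methylpropanoic acid
Product: 27 (2S)-2-methyl-2,3-bis[(triethylsilyl)oxy]propanoic acid, via silyl ester 26 (not isolated)
Conditions: Et3SiOTf (3.3 equiv), 2,6-lutidine, CH2Cl2, −78 to 0 °C; then MeOH/H2O, 0 °C to rt
Reagents that add atoms: triethylsilyl trifluoromethanesulfonate, CC[Si](CC)(CC)OS(=O)(=O)C(F)(F)F
Why: The silyl triflate silylates both hydroxyls (including the tertiary one) and the acid; only the labile silyl ester is hydrolysed in aqueous methanol.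

**Step 14**
Reactants: 10 (5S)-3-(bromomethyl)-5-[(2S)-2-methylbut-3-en-1-yl]furan-2(5H)-one; 22 (2E)-2-(2-oxoethyl)penta-2,4-dien-1-yl acetate
Product: 29 (2E)-2-{(2R)-2-hydroxy-2-[(2S,3S)-4-methylidene-2-[(2S)-2-methylbut-3-en-1-yl]-5-oxooxolan-3-yl]ethyl}penta-2,4-dien-1-yl acetate, via allylzinc bromide 28 (not isolated)
Conditions: Zn dust, THF/sat. aq. NH4Cl (2:1), 0 °C to rt
Reagents that add atoms: none
Why: Zinc Barbier allylation (SE2' through a Zimmerman–Traxler chair): the allylzinc adds through C7 on the face anti to the C6 side chain (trans lactone), and with the ring carbon fixed in the E position and the aldehyde residue equatorial it gives the 7,8-anti carbinol (8R), regenerating the α-methylene lactone.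

**Step 15**
Reactants: 29 (2E)-2-{(2R)-2-hydroxy-2-[(2S,3S)-4-methylidene-2-[(2S)-2-methylbut-3-en-1-yl]-5-oxooxolan-3-yl]ethyl}penta-2,4-dien-1-yl acetate; 27 (2S)-2-methyl-2,3-bis[(triethylsilyl)oxy]propanoic acid
Product: 31 (1R,3E)-3-(acetoxymethyl)-1-[(2S,3R)-4-methylidene-2-[(2S)-2-methylbut-3-en-1-yl]-5-oxooxolan-3-yl]hexa-3,5-dien-1-yl (2S)-2-methyl-2,3-bis[(triethylsilyl)oxy]propanoate, via mixed anhydride 30 (not isolated)
Conditions: 27, 2,4,6-Cl3C6H2COCl, Et3N, toluene, rt; then 29, DMAP, toluene, rt to 40 °C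
Reagents that add atoms: none
Why: Yamaguchi esterification through the mixed anhydride and acylpyridinium acylates the hindered C8 carbinol without touching any stereocentre, and removes the free hydroxyl that could translactonise.

**Step 16**
Reactants: 31 (1R,3E)-3-(acetoxymethyl)-1-[(2S,3R)-4-methylidene-2-[(2S)-2-methylbut-3-en-1-yl]-5-oxooxolan-3-yl]hexa-3,5-dien-1-yl (2S)-2-methyl-2,3-bis[(triethylsilyl)oxy]propanoate
Product: 32 [(3aR,4R,6E,8Z,10S,11aS)-10-methyl-3-methylidene-4-{[(2S)-2-methyl-2,3-bis(triethylsilyloxy)propanoyl]oxy}-2-oxo-2,3,3a,4,5,10,11,11a-octahydrocyclodeca[b]furan-6-yl]methyl acetate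
Conditions: second-generation Hoveyda–Grubbs catalyst (10 mol %), toluene (1 mM), 80 °C, argon sparge
Reagents that add atoms: none
Why: Ring-closing metathesis joins the C3 vinyl group to the terminal alkene of the diene (the trisubstituted C1=C10 and the electron-poor exo-methylene do not react); the ten-membered ring can hold the new C2=C3 bond only as Z beside the ring-cis C1=C10 bond.

**Step 17**
Reactants: 32 [(3aR,4R,6E,8Z,10S,11aS)-10-methyl-3-methylidene-4-{[(2S)-2-methyl-2,3-bis(triethylsilyloxy)propanoyl]oxy}-2-oxo-2,3,3a,4,5,10,11,11a-octahydrocyclodeca[b]furan-6-yl]methyl acetate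
Product: 34 [(3aR,4R,6E,8Z,10S,11aS)-4-{[(2S)-2,3-dihydroxy-2-methylpropanoyl]oxy}-10-methyl-3-methylidene-2-oxo-2,3,3a,4,5,10,11,11a-octahydrocyclodeca[b]furan-6-yl]methyl acetate (CNP0347302.1), via mono-silyl ether 33 (not isolated)
Conditions: HF·pyridine, pyridine, THF, 0 °C to rt
Reagents that add atoms: none
Why: Buffered fluoride removes both triethylsilyl ethers (primary first) without affecting the allylic acetate, the ester or the α-methylene lactone.

## Compound list

1 | (3S)-3,7-dimethylocta-1,6-diene ((S)-β-citronellene) | CC(C)=CCC[C@H](C)C=C | starting material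
2 | 3,3-dimethyl-5-[(3S)-3-methylpent-4-en-1-yl]-1,2,4-trioxolane (C5 epimers) | CC1(C)OOC(CC[C@H](C)C=C)O1 | intermediate (not isolated)
3 | (4S)-4-methylhex-5-enal | O=CCC[C@H](C)C=C | intermediate
4 | (2S,4S)-4-methyl-2-[(2,2,6,6-tetramethylpiperidin-1-yl)oxy]hex-5-enal | O=C[C@@H](ON1C(C)(C)CCCC1(C)C)C[C@H](C)C=C | intermediate
5 | methyl acrylate | C=CC(=O)OC | starting material
6 | methyl (4S,6S)-3-hydroxy-6-methyl-2-methylidene-4-[(2,2,6,6-tetramethylpiperidin-1-yl)oxy]oct-7-enoate (C3 epimers) | C=C(C(=O)OC)C(O)[C@@H](ON1C(C)(C)CCCC1(C)C)C[C@H](C)C=C | intermediate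
7 | methyl (4S,6S)-3,4-dihydroxy-6-methyl-2-methylideneoct-7-enoate (C3 epimers) | C=C(C(=O)OC)C(O)[C@@H](O)C[C@H](C)C=C | intermediate (not isolated)
8 | (5S)-4-hydroxy-3-methylidene-5-[(2S)-2-methylbut-3-en-1-yl]oxolan-2-one (C4 epimers) | C=C1C(=O)O[C@@H](C[C@H](C)C=C)C1O | intermediate
9 | (2S)-4-methylidene-2-[(2S)-2-methylbut-3-en-1-yl]-5-oxooxolan-3-yl methanesulfonate (C3 epimers) | C=C1C(=O)O[C@@H](C[C@H](C)C=C)C1OS(C)(=O)=O | intermediate (not isolated)
10 | (5S)-3-(bromomethyl)-5-[(2S)-2-methylbut-3-en-1-yl]furan-2(5H)-one | BrCC1=C[C@H](C[C@H](C)C=C)OC1=O | intermediate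
11 | triethyl phosphonoacetate | CCOC(=O)CP(=O)(OCC)OCC | starting material
12 | (2-bromoethoxy)(tert-butyl)dimethylsilane | CC(C)(C)[Si](C)(C)OCCBr | starting material
13 | sodium salt of triethyl phosphonoacetate | [Na+].CCOC(=O)[CH-]P(=O)(OCC)OCC | intermediate (not isolated)
14 | ethyl 4-[(tert-butyldimethylsilyl)oxy]-2-(diethoxyphosphoryl)butanoate (racemic) | CCOC(=O)C(CCO[Si](C)(C)C(C)(C)C)P(=O)(OCC)OCC | intermediate
15 | acrolein | C=CC=O | starting material
16 | sodium salt of 14 | [Na+].CCOC(=O)[C-](CCO[Si](C)(C)C(C)(C)C)P(=O)(OCC)OCC | intermediate (not isolated)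
17 | ethyl (2E)-2-{2-[(tert-butyldimethylsilyl)oxy]ethyl}penta-2,4-dienoate | CCOC(=O)/C(CCO[Si](C)(C)C(C)(C)C)=C/C=C | intermediate
18 | (2E)-2-{2-[(tert-butyldimethylsilyl)oxy]ethyl}penta-2,4-dienal | O=C/C(CCO[Si](C)(C)C(C)(C)C)=C/C=C | intermediate (not isolated)
19 | (2E)-2-{2-[(tert-butyldimethylsilyl)oxy]ethyl}penta-2,4-dien-1-ol | OC/C(CCO[Si](C)(C)C(C)(C)C)=C/C=C | intermediate
20 | (2E)-2-{2-[(tert-butyldimethylsilyl)oxy]ethyl}penta-2,4-dien-1-yl acetate | CC(=O)OC/C(CCO[Si](C)(C)C(C)(C)C)=C/C=C | intermediate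
21 | (2E)-2-(2-hydroxyethyl)penta-2,4-dien-1-yl acetate | CC(=O)OC/C(CCO)=C/C=C | intermediate
22 | (2E)-2-(2-oxoethyl)penta-2,4-dien-1-yl acetate | CC(=O)OC/C(CC=O)=C/C=C | intermediate
23 | (2R)-3-bromo-2-hydroxy-2-methylpropanoic acid | O=C(O)[C@@](C)(O)CBr | starting material
24 | sodium (2S)-2-methyloxirane-2-carboxylate | [Na+].[O-]C(=O)[C@@]1(C)OC1 | intermediate (not isolated)
25 | (2S)-2,3-dihydroxy-2-methylpropanoic acid | O=C(O)[C@@](C)(O)CO | intermediate
26 | triethylsilyl (2S)-2-methyl-2,3-bis[(triethylsilyl)oxy]propanoate | CC[Si](CC)(CC)OC(=O)[C@@](C)(O[Si](CC)(CC)CC)CO[Si](CC)(CC)CC | intermediate (not isolated)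
27 | (2S)-2-methyl-2,3-bis[(triethylsilyl)oxy]propanoic acid | O=C(O)[C@@](C)(O[Si](CC)(CC)CC)CO[Si](CC)(CC)CC | intermediate
28 | bromo{[(5S)-5-[(2S)-2-methylbut-3-en-1-yl]-2-oxo-2,5-dihydrofuran-3-yl]methyl}zinc | Br[Zn]CC1=C[C@H](C[C@H](C)C=C)OC1=O | intermediate (not isolated)
29 | (2E)-2-{(2R)-2-hydroxy-2-[(2S,3S)-4-methylidene-2-[(2S)-2-methylbut-3-en-1-yl]-5-oxooxolan-3-yl]ethyl}penta-2,4-dien-1-yl acetate | C=C1C(=O)O[C@@H](C[C@H](C)C=C)[C@@H]1[C@H](O)C/C(COC(C)=O)=C\C=C | intermediate
30 | 2,4,6-trichlorobenzoic (2S)-2-methyl-2,3-bis[(triethylsilyl)oxy]propanoic anhydride | O=C(OC(=O)c1c(Cl)cc(Cl)cc1Cl)[C@@](C)(O[Si](CC)(CC)CC)CO[Si](CC)(CC)CC | intermediate (not isolated)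
31 | (1R,3E)-3-(acetoxymethyl)-1-[(2S,3R)-4-methylidene-2-[(2S)-2-methylbut-3-en-1-yl]-5-oxooxolan-3-yl]hexa-3,5-dien-1-yl (2S)-2-methyl-2,3-bis[(triethylsilyl)oxy]propanoate | C=C1C(=O)O[C@@H](C[C@H](C)C=C)[C@@H]1[C@H](OC(=O)[C@@](C)(O[Si](CC)(CC)CC)CO[Si](CC)(CC)CC)C/C(COC(C)=O)=C\C=C | intermediate
32 | [(3aR,4R,6E,8Z,10S,11aS)-10-methyl-3-methylidene-4-{[(2S)-2-methyl-2,3-bis(triethylsilyloxy)propanoyl]oxy}-2-oxo-2,3,3a,4,5,10,11,11a-octahydrocyclodeca[b]furan-6-yl]methyl acetate | C=C1C(=O)O[C@H]2C[C@H](C)/C=C\C=C(\COC(C)=O)C[C@@H](OC(=O)[C@@](C)(O[Si](CC)(CC)CC)CO[Si](CC)(CC)CC)[C@H]12 | intermediate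
33 | [(3aR,4R,6E,8Z,10S,11aS)-4-{[(2S)-3-hydroxy-2-methyl-2-(triethylsilyloxy)propanoyl]oxy}-10-methyl-3-methylidene-2-oxo-2,3,3a,4,5,10,11,11a-octahydrocyclodeca[b]furan-6-yl]methyl acetate | C=C1C(=O)O[C@H]2C[C@H](C)/C=C\C=C(\COC(C)=O)C[C@@H](OC(=O)[C@@](C)(O[Si](CC)(CC)CC)CO)[C@H]12 | intermediate (not isolated)
34 | [(3aR,4R,6E,8Z,10S,11aS)-4-{[(2S)-2,3-dihydroxy-2-methylpropanoyl]oxy}-10-methyl-3-methylidene-2-oxo-2,3,3a,4,5,10,11,11a-octahydrocyclodeca[b]furan-6-yl]methyl acetate | C=C1C(=O)O[C@H]2C[C@H](C)/C=C\C=C(\COC(C)=O)C[C@@H](OC(=O)[C@@](C)(O)CO)[C@H]12 | target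

## Step count and risks

Total: 17 steps (5 for the bromobutenolide, 6 for the dienal, 2 for the side-chain acid, 4 after the union).
Longest linear sequence: 10 steps (steps 6–11, then 14–17).

The three steps most likely to fail:

- **Step 16 (ring-closing metathesis).** Closing a ten-membered ring onto a diene terminus can stall or oligomerise, and the bulky C8 ester may disfavour the reactive conformer. The fallback changes the cyclisation substrate and the order of events: it sets out from 29 and closes the ring on the free carbinol (same ruthenium catalyst, toluene, 80 °C, high dilution) to give the macrocyclic carbinol F5. The ring alcohol of F5 is then acylated with 27 through the mixed anhydride 30 (Yamaguchi), and the route is rejoined at 32.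

- **Step 14 (Barbier coupling).** Aldehyde 22 can isomerise into conjugation in the aqueous medium, and the open organozinc may give a lower diastereomer ratio than hoped. The fallback replaces the in-situ organozinc by a preformed boron reagent under anhydrous conditions: it sets out from 10, which is borylated with B2pin2 and Pd2(dba)3 (cat.) in THF at 60 °C to give the pinacol allylboronate F3. Allylboration of 22 with F3 (Sc(OTf)3 cat., toluene, −78 °C) runs through a closed chair and gives the lactone O-boryl adduct F4. Mild aqueous hydrolysis of F4 returns the route at 29.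

- **Step 3 (Morita–Baylis–Hillman reaction).** The aldehyde 4 carries a very bulky α-substituent and the amine-catalysed addition may be too slow. The fallback uses a stoichiometric acrylate α-anion equivalent: it sets out from 4, which is treated with the lithium enolate of methyl 3-(dimethylamino)propanoate (LiN(i-Pr)2, THF, −78 °C) to give the β-hydroxy amino ester F1. Methylation of F1 with MeI gives the trimethylammonium iodide F2, and E1cB elimination from F2 with DBU returns the route at 6.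

## Further compounds

F1 | step 3 | methyl (4S,6S)-2-[(dimethylamino)methyl]-3-hydroxy-6-methyl-4-[(2,2,6,6-tetramethylpiperidin-1-yl)oxy]oct-7-enoate (C2/C3 epimers) | CN(C)CC(C(=O)OC)C(O)[C@@H](ON1C(C)(C)CCCC1(C)C)C[C@H](C)C=C
F2 | step 3 | [(4S,6S)-3-hydroxy-2-(methoxycarbonyl)-6-methyl-4-[(2,2,6,6-tetramethylpiperidin-1-yl)oxy]oct-7-en-1-yl]trimethylammonium iodide | C[N+](C)(C)CC(C(=O)OC)C(O)[C@@H](ON1C(C)(C)CCCC1(C)C)C[C@H](C)C=C.[I-]
F3 | step 14 | (5S)-5-[(2S)-2-methylbut-3-en-1-yl]-3-[(4,4,5,5-tetramethyl-1,3,2-dioxaborolan-2-yl)methyl]furan-2(5H)-one | CC1(C)OB(CC2=C[C@H](C[C@H](C)C=C)OC2=O)OC1(C)C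
F4 | step 14 | (2E)-2-{(2R)-2-[(2S,3S)-4-methylidene-2-[(2S)-2-methylbut-3-en-1-yl]-5-oxooxolan-3-yl]-2-[(4,4,5,5-tetramethyl-1,3,2-dioxaborolan-2-yl)oxy]ethyl}penta-2,4-dien-1-yl acetate | C=C1C(=O)O[C@@H](C[C@H](C)C=C)[C@@H]1[C@H](OB2OC(C)(C)C(C)(C)O2)C/C(COC(C)=O)=C\C=C
F5 | step 16 | [(3aS,4R,6E,8Z,10S,11aS)-4-hydroxy-10-methyl-3-methylidene-2-oxo-2,3,3a,4,5,10,11,11a-octahydrocyclodeca[b]furan-6-yl]methyl acetate | C=C1C(=O)O[C@H]2C[C@H](C)/C=C\C=C(\COC(C)=O)C[C@@H](O)[C@H]12
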